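**Plan**
- Retrosynthesis first cuts the two ArCH2–C bonds joining the central ring to the outer triketone rings (o-quinone methide alkylations), then the aryl–butanoyl bond (anionic Fries), then two bonds of the central benzene ring.
- Enabling feature: the central ring alternates O and C substituents, and both CH2-bearing carbons (C3, C5) flank the C4 oxygen. This is the pattern left when a siloxyalkyne is inserted between C1 and C2 of a 3-silyloxy-2-(silyloxymethyl)cyclobutenone (new bonds C2–C3 and C4–C5).
- One silyl propargyl ether supplies both partners: oxidation and silylation give the siloxyalkyne, and ketene [2+2] cycloaddition converts part of it into the cyclobutenone.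
- Forward order: the central benzene ring is the only ring built (step 3); bromination and acyl transfer install the butanoyl group; the two outer rings come from phloroglucinol (acylation, dearomatising gem-dimethylation) and are attached last.
- Stereochemistry: the target has no stereocentre; the one transient quaternary centre (vinylcyclobutenone 7) is racemic and is destroyed on ring opening.

Key step: step 3

Remark: the target is taken as the drawn enol tautomer of a freely equilibrating triketone system, and the cyclobutenone oxygen carries a triisopropylsilyl group so that every protecting group is removed by fluoride in the last step.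

**Step 1**
Reactants: 1 tert-butyldimethyl(prop-2-yn-1-yloxy)silane
Product: 4 triisopropyl{[3-(tert-butyldimethylsilyloxy)prop-1-yn-1-yl]oxy}silane, via lithium acetylide 2 (not isolated), via lithium ynolate 3 (not isolated)
Conditions: n-BuLi, THF, −78 °C; added to t-BuOOLi [t-BuOOH, LiN(SiMe3)2, THF, −78 °C], −78 → 0 °C; then i-Pr3SiOTf, −78 → 0 °C; aqueous work-up
Reagents that add atoms: tert-butyl hydroperoxide, CC(C)(C)OO; triisopropylsilyl trifluoromethanesulfonate, CC(C)[Si](OS(=O)(=O)C(F)(F)F)(C(C)C)C(C)C
Why: Oxidation of the lithium acetylide at carbon by lithium tert-butylperoxide gives the ynolate, and the bulky silyl triflate traps this ambident anion on oxygen (acetylide-to-ynolate oxidation followed by O-silylation), the silyl propargyl ether being inert to the bases used.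

**Step 2**
Reactants: 4 triisopropyl{[3-(tert-butyldimethylsilyloxy)prop-1-yn-1-yl]oxy}silane
Product: 5 2-[(tert-butyldimethylsilyloxy)methyl]-3-(triisopropylsilyloxy)cyclobut-2-en-1-one
Conditions: ketene gas (from pyrolysis of acetone), CH2Cl2, 0 °C → rt; rapid filtration through Et3N-deactivated silica
Reagents that add atoms: ketene, C=C=O
Why: Ketene–ynol ether [2+2] cycloaddition, in which the alkyne carbon remote from oxygen bonds to the ketene carbonyl carbon, so the silyloxymethyl group should end up at C2 next to the ketone and the silyloxy group at C3.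

**Step 3**
Reactants: 5 2-[(tert-butyldimethylsilyloxy)methyl]-3-(triisopropylsilyloxy)cyclobut-2-en-1-one; 4 triisopropyl{[3-(tert-butyldimethylsilyloxy)prop-1-yn-1-yl]oxy}silane (slight excess)
Product: 10 2,4-bis[(tert-butyldimethylsilyloxy)methyl]-3,5-bis(triisopropylsilyloxy)phenol, via vinylketene 6 (not isolated), via 4-vinylcyclobutenone 7 (not isolated), via dienylketene 8 (not isolated), via cyclohexa-2,4-dienone 9 (not isolated)
Conditions: toluene (degassed), sealed tube, 80 → 110 °C
Reagents that add atoms: none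
Why: Thermal 4π-electrocyclic opening of 5 (cleavage of C1–C4) should give the 2-silyloxy vinylketene 6, which adds to 4 in a polarised [2+2] cycloaddition to give 7; a second 4π opening gives dienylketene 8, and 6π closure followed by enolisation of 9 delivers phenol 10. This is the Danheiser benzannulation of a cyclobutenone with a siloxyalkyne, applied here to an oxygenated cyclobutenone (a vinylogous silyl ester). The one ring formed, the central benzene ring, closes by disrotatory 6π electrocyclisation of the (3E)-dienylketene; this re-forms the C(OH)–CH bond after the alkyne has been inserted between the carbonyl carbon and C2 of 5, so the two new skeletal bonds are C(OH)–C(CH2OSi) and C(OSi)–C(CH2OSi). No stereocentre is created in 10; the quaternary carbon of 7 forms as a racemate and is lost on ring opening. The step needs regiocontrol in the ketene–alkyne [2+2], and the polarisation of the siloxyalkyne secures it: its carbon remote from oxygen bonds to the ketene carbonyl carbon, which places the alkyne oxygen between the two CH2-bearing carbons and leaves the former cyclobutenone CH2 as the single unsubstituted ring position.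

**Step 4**
Reactants: 10 2,4-bis[(tert-butyldimethylsilyloxy)methyl]-3,5-bis(triisopropylsilyloxy)phenol
Product: 11 6-bromo-2,4-bis[(tert-butyldimethylsilyloxy)methyl]-3,5-bis(triisopropylsilyloxy)phenol
Conditions: NBS, CH2Cl2, −78 → −20 °C, dark
Reagents that add atoms: N-bromosuccinimide, O=C1CCC(=O)N1Br
Why: Electrophilic aromatic bromination at the only unsubstituted ring carbon, which is ortho to the free hydroxyl and ortho/para to the two silyloxy groups, with a reagent that releases no acid able to ionise the benzylic silyl ethers.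

**Step 5**
Reactants: 11 6-bromo-2,4-bis[(tert-butyldimethylsilyloxy)methyl]-3,5-bis(triisopropylsilyloxy)phenol; 12 butanoyl chloride
Product: 13 6-bromo-2,4-bis[(tert-butyldimethylsilyloxy)methyl]-3,5-bis(triisopropylsilyloxy)phenyl butanoate
Conditions: Et3N, DMAP (cat.), CH2Cl2, 0 °C → rt
Reagents that add atoms: none
Why: DMAP-catalysed O-acylation of the phenol places the butanoyl group next to the bromine for the intramolecular transfer that follows.

**Step 6**
Reactants: 13 6-bromo-2,4-bis[(tert-butyldimethylsilyloxy)methyl]-3,5-bis(triisopropylsilyloxy)phenyl butanoate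
Product: 15 1-{3,5-bis[(tert-butyldimethylsilyloxy)methyl]-2-hydroxy-4,6-bis(triisopropylsilyloxy)phenyl}butan-1-one, via aryllithium 14 (not isolated)
Conditions: t-BuLi (2.1 equiv), THF/Et2O, −95 → −78 °C; then AcOH, −78 °C
Reagents that add atoms: none
Why: Bromine–lithium exchange followed by anionic Fries rearrangement (1,3 O→C acyl shift), in which the aryllithium should attack the neighbouring ester faster than any external reagent and the resulting phenoxide shields the ketone from further addition.

**Step 7**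
Reactants: 16 phloroglucinol; 12 butanoyl chloride
Product: 17 1-(2,4,6-trihydroxyphenyl)butan-1-one
Conditions: AlCl3, PhNO2/CH2Cl2, rt → 50 °C; ice/aq. HCl
Reagents that add atoms: none
Why: Friedel–Crafts acylation of phloroglucinol, where the first acyl group deactivates the ring so that mono-acylation should prevail.

**Step 8**
Reactants: 17 1-(2,4,6-trihydroxyphenyl)butan-1-one
Product: 19 2-butanoyl-3,5-dihydroxy-4,4-dimethylcyclohexa-2,5-dien-1-one (butyrylfilicinic acid), via 3-methyl acylphloroglucinol 18 (not isolated)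
Conditions: NaOMe (3.5 equiv), MeI (2.2 equiv), MeOH, 0 °C → rt; aq. HCl; chromatography
Reagents that add atoms: iodomethane, CI
Why: Dearomatising double C-methylation of the acylphloroglucinol polyanion (the established route to acylfilicinic acids), in which the second methyl group enters at the already methylated, most electron-rich carbon and blocks it as a quaternary centre; selectivity over other C-methylation patterns is expected to be modest, so separation is planned.

**Step 9**
Reactants: 15 1-{3,5-bis[(tert-butyldimethylsilyloxy)methyl]-2-hydroxy-4,6-bis(triisopropylsilyloxy)phenyl}butan-1-one; 19 2-butanoyl-3,5-dihydroxy-4,4-dimethylcyclohexa-2,5-dien-1-one (2.5 equiv)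
Product: 24 1-{2,4,6-trihydroxy-3,5-bis[(5-butanoyl-2,4-dihydroxy-3,3-dimethyl-6-oxocyclohexa-1,4-dien-1-yl)methyl]phenyl}butan-1-one (the target), via bis-phenol 20 (not isolated), via first o-quinone methide 21 (not isolated), via mono-adduct 22 (not isolated), via second o-quinone methide 23 (not isolated)
Conditions: Bu4NF (5 equiv), THF, 0 °C → rt (to 40 °C if needed); then 1 M HCl to pH 3
Reagents that add atoms: none
Why: Fluoride frees the two aryl oxygens, each phenoxide expels the neighbouring benzylic silanolate to form an o-quinone methide, and the filicinate enolate adds through its only CH carbon in a Michael reaction (fluoride-triggered o-quinone methide alkylation, the same bond formation as in the alkaline formaldehyde coupling of acylphloroglucinols), the sequence then repeating at the second benzylic carbon.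

**Compound list**
1 | tert-butyldimethyl(prop-2-yn-1-yloxy)silane | C#CCO[Si](C)(C)C(C)(C)C | starting material
2 | lithium 3-(tert-butyldimethylsilyloxy)prop-1-yn-1-ide | [Li]C#CCO[Si](C)(C)C(C)(C)C | intermediate
3 | lithium 3-(tert-butyldimethylsilyloxy)prop-1-yn-1-olate | [Li]OC#CCO[Si](C)(C)C(C)(C)C | intermediate
4 | triisopropyl{[3-(tert-butyldimethylsilyloxy)prop-1-yn-1-yl]oxy}silane | CC(C)[Si](OC#CCO[Si](C)(C)C(C)(C)C)(C(C)C)C(C)C | intermediate
5 | 2-[(tert-butyldimethylsilyloxy)methyl]-3-(triisopropylsilyloxy)cyclobut-2-en-1-one | O=C1CC(O[Si](C(C)C)(C(C)C)C(C)C)=C1CO[Si](C)(C)C(C)(C)C | intermediate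
6 | 2-[(tert-butyldimethylsilyloxy)methyl]-3-(triisopropylsilyloxy)buta-1,3-dien-1-one (vinylketene) | O=C=C(CO[Si](C)(C)C(C)(C)C)C(=C)O[Si](C(C)C)(C(C)C)C(C)C | intermediate
7 | racemic 2,4-bis[(tert-butyldimethylsilyloxy)methyl]-3-(triisopropylsilyloxy)-4-[1-(triisopropylsilyloxy)ethenyl]cyclobut-2-en-1-one | O=C1C(CO[Si](C)(C)C(C)(C)C)=C(O[Si](C(C)C)(C(C)C)C(C)C)C1(CO[Si](C)(C)C(C)(C)C)C(=C)O[Si](C(C)C)(C(C)C)C(C)C | intermediate
8 | (3E)-2,4-bis[(tert-butyldimethylsilyloxy)methyl]-3,5-bis(triisopropylsilyloxy)hexa-1,3,5-trien-1-one (dienylketene) | O=C=C(CO[Si](C)(C)C(C)(C)C)/C(O[Si](C(C)C)(C(C)C)C(C)C)=C(CO[Si](C)(C)C(C)(C)C)\C(=C)O[Si](C(C)C)(C(C)C)C(C)C | intermediate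
9 | 2,4-bis[(tert-butyldimethylsilyloxy)methyl]-3,5-bis(triisopropylsilyloxy)cyclohexa-2,4-dien-1-one | O=C1CC(O[Si](C(C)C)(C(C)C)C(C)C)=C(CO[Si](C)(C)C(C)(C)C)C(O[Si](C(C)C)(C(C)C)C(C)C)=C1CO[Si](C)(C)C(C)(C)C | intermediate
10 | 2,4-bis[(tert-butyldimethylsilyloxy)methyl]-3,5-bis(triisopropylsilyloxy)phenol | Oc1cc(O[Si](C(C)C)(C(C)C)C(C)C)c(CO[Si](C)(C)C(C)(C)C)c(O[Si](C(C)C)(C(C)C)C(C)C)c1CO[Si](C)(C)C(C)(C)C | intermediate
11 | 6-bromo-2,4-bis[(tert-butyldimethylsilyloxy)methyl]-3,5-bis(triisopropylsilyloxy)phenol | Oc1c(Br)c(O[Si](C(C)C)(C(C)C)C(C)C)c(CO[Si](C)(C)C(C)(C)C)c(O[Si](C(C)C)(C(C)C)C(C)C)c1CO[Si](C)(C)C(C)(C)C | intermediate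
12 | butanoyl chloride | CCCC(Cl)=O | starting material
13 | 6-bromo-2,4-bis[(tert-butyldimethylsilyloxy)methyl]-3,5-bis(triisopropylsilyloxy)phenyl butanoate | CCCC(=O)Oc1c(Br)c(O[Si](C(C)C)(C(C)C)C(C)C)c(CO[Si](C)(C)C(C)(C)C)c(O[Si](C(C)C)(C(C)C)C(C)C)c1CO[Si](C)(C)C(C)(C)C | intermediate
14 | 6-lithio-2,4-bis[(tert-butyldimethylsilyloxy)methyl]-3,5-bis(triisopropylsilyloxy)phenyl butanoate | CCCC(=O)Oc1c([Li])c(O[Si](C(C)C)(C(C)C)C(C)C)c(CO[Si](C)(C)C(C)(C)C)c(O[Si](C(C)C)(C(C)C)C(C)C)c1CO[Si](C)(C)C(C)(C)C | intermediate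
15 | 1-{3,5-bis[(tert-butyldimethylsilyloxy)methyl]-2-hydroxy-4,6-bis(triisopropylsilyloxy)phenyl}butan-1-one | CCCC(=O)c1c(O)c(CO[Si](C)(C)C(C)(C)C)c(O[Si](C(C)C)(C(C)C)C(C)C)c(CO[Si](C)(C)C(C)(C)C)c1O[Si](C(C)C)(C(C)C)C(C)C | intermediate
16 | phloroglucinol (benzene-1,3,5-triol) | Oc1cc(O)cc(O)c1 | starting material
17 | 1-(2,4,6-trihydroxyphenyl)butan-1-one | CCCC(=O)c1c(O)cc(O)cc1O | intermediate
18 | 1-(2,4,6-trihydroxy-3-methylphenyl)butan-1-one | CCCC(=O)c1c(O)cc(O)c(C)c1O | intermediate
19 | 2-butanoyl-3,5-dihydroxy-4,4-dimethylcyclohexa-2,5-dien-1-one (butyrylfilicinic acid) | CCCC(=O)C1=C(O)C(C)(C)C(O)=CC1=O | intermediate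
20 | 1-{3,5-bis[(tert-butyldimethylsilyloxy)methyl]-2,4,6-trihydroxyphenyl}butan-1-one | CCCC(=O)c1c(O)c(CO[Si](C)(C)C(C)(C)C)c(O)c(CO[Si](C)(C)C(C)(C)C)c1O | intermediate
21 | 4-butanoyl-2-[(tert-butyldimethylsilyloxy)methyl]-3,5-dihydroxy-6-methylidenecyclohexa-2,4-dien-1-one | CCCC(=O)C1=C(O)C(=C)C(=O)C(CO[Si](C)(C)C(C)(C)C)=C1O | intermediate
22 | 1-{3-[(5-butanoyl-2,4-dihydroxy-3,3-dimethyl-6-oxocyclohexa-1,4-dien-1-yl)methyl]-5-[(tert-butyldimethylsilyloxy)methyl]-2,4,6-trihydroxyphenyl}butan-1-one | CCCC(=O)c1c(O)c(CC2=C(O)C(C)(C)C(O)=C(C(=O)CCC)C2=O)c(O)c(CO[Si](C)(C)C(C)(C)C)c1O | intermediate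
23 | 4-butanoyl-2-[(5-butanoyl-2,4-dihydroxy-3,3-dimethyl-6-oxocyclohexa-1,4-dien-1-yl)methyl]-3,5-dihydroxy-6-methylidenecyclohexa-2,4-dien-1-one | CCCC(=O)C1=C(O)C(=C)C(=O)C(CC2=C(O)C(C)(C)C(O)=C(C(=O)CCC)C2=O)=C1O | intermediate
24 | 1-{2,4,6-trihydroxy-3,5-bis[(5-butanoyl-2,4-dihydroxy-3,3-dimethyl-6-oxocyclohexa-1,4-dien-1-yl)methyl]phenyl}butan-1-one (CNP0287270.0) | CCCC(=O)C1=C(O)C(C)(C)C(O)=C(Cc2c(O)c(CC3=C(O)C(C)(C)C(O)=C(C(=O)CCC)C3=O)c(O)c(C(=O)CCC)c2O)C1=O | target

**Step count and risks**
Total steps: 9. Longest linear sequence: 7 steps (steps 1, 2, 3, 4, 5, 6 and 9, from 1 to 24).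

Steps most likely to fail:

1. Step 9. The quinone methides may self-condense before the filicinate captures them, and the basic medium may cause retro-Michael exchange of the methylene bridges, scrambling the product towards symmetrical by-products. The fallback sets out from 15 and returns at 24, and replaces the anionic cascade by acid-mediated benzylation with the phenols still protected. Selective hydrolysis of the benzylic silyl ethers of 15 (AcOH/THF/H2O, rt; the aryl silyl ethers persist) gives 1-[2-hydroxy-3,5-bis(hydroxymethyl)-4,6-bis(triisopropylsilyloxy)phenyl]butan-1-one F1. Condensation of F1 with two equivalents of 19 (TsOH cat., toluene, 4 Å sieves, rt → 40 °C) lets the enol capture the stabilised benzylic cations and gives 1-{2-hydroxy-4,6-bis(triisopropylsilyloxy)-3,5-bis[(5-butanoyl-2,4-dihydroxy-3,3-dimethyl-6-oxocyclohexa-1,4-dien-1-yl)methyl]phenyl}butan-1-one F2. HF·pyridine in THF at 0 °C then frees the two phenols to give 24.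

2. Step 3. Electrocyclic opening of the vinylogous silyl ester may be slow, or the [2+2] between two fully substituted π-systems may be sterically retarded, so that the vinylketene dimerises or acylates the product phenol. The fallback sets out from 17 and 19 and returns at 24; it takes the central ring from phloroglucinol instead of building it. A double Mannich reaction of 17 (aq. CH2O, Me2NH, EtOH, rt) gives 1-{3,5-bis[(dimethylamino)methyl]-2,4,6-trihydroxyphenyl}butan-1-one F3. Heating F3 with two equivalents of 19 (dioxane, 90 °C) expels dimethylamine, and the o-quinone methides so formed are trapped by 19 to give 24.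

3. Step 6. Anionic migration of the neighbouring triisopropylsilyl group to the lithiated carbon, or addition of the alkyllithium to the ester before exchange, may compete with acyl transfer. The fallback sets out from 10 and returns at 15; it avoids both the bromide and the aryllithium. Acylation of 10 with 12 (Et3N, DMAP, CH2Cl2) gives 2,4-bis[(tert-butyldimethylsilyloxy)methyl]-3,5-bis(triisopropylsilyloxy)phenyl butanoate F4. Photo-Fries rearrangement of F4 (254 nm, cyclohexane, rt), a radical-pair acyl shift, can only deliver the acyl group to the single free ortho carbon and gives 15.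

**Further compounds**
F1 | step 9 | 1-[2-hydroxy-3,5-bis(hydroxymethyl)-4,6-bis(triisopropylsilyloxy)phenyl]butan-1-one | CCCC(=O)c1c(O)c(CO)c(O[Si](C(C)C)(C(C)C)C(C)C)c(CO)c1O[Si](C(C)C)(C(C)C)C(C)C
F2 | step 9 | 1-{2-hydroxy-4,6-bis(triisopropylsilyloxy)-3,5-bis[(5-butanoyl-2,4-dihydroxy-3,3-dimethyl-6-oxocyclohexa-1,4-dien-1-yl)methyl]phenyl}butan-1-one | CCCC(=O)c1c(O)c(CC2=C(O)C(C)(C)C(O)=C(C(=O)CCC)C2=O)c(O[Si](C(C)C)(C(C)C)C(C)C)c(CC2=C(O)C(C)(C)C(O)=C(C(=O)CCC)C2=O)c1O[Si](C(C)C)(C(C)C)C(C)C
F3 | step 3 | 1-{3,5-bis[(dimethylamino)methyl]-2,4,6-trihydroxyphenyl}butan-1-one | CCCC(=O)c1c(O)c(CN(C)C)c(O)c(CN(C)C)c1O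
F4 | step 6 | 2,4-bis[(tert-butyldimethylsilyloxy)methyl]-3,5-bis(triisopropylsilyloxy)phenyl butanoate | CCCC(=O)Oc1cc(O[Si](C(C)C)(C(C)C)C(C)C)c(CO[Si](C)(C)C(C)(C)C)c(O[Si](C(C)C)(C(C)C)C(C)C)c1CO[Si](C)(C)C(C)(C)C
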